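Start with the easy step: substrate meets reagent and gives target, and the question is how much of the reagent goes that way.

    substrate + reagent → target (k1 = 0.136 /M/s)
    substrate + 2 reagent → side product (k2 = 1.66 /M²/s)
    target ⇌ isomer of the product (K3 = 0.350, k3 = 0.00122 /s)

common to all: time 2.5 min
- ochre: substrate 0.20 M (in portions, 2, over 1.0 min); reagent 0.180 M; first portion at the start, last at 1.0 min
- violet: substrate 0.20 M; reagent 0.180 M (fed, over 1.0 min); all else is in the flask from the start; the feed brings no volume worth counting
- green: substrate 0.20 M; reagent 0.180 M; everything together at the start
- teal: substrate 0.20 M (fed, over 1.0 min); reagent 0.180 M; all else is in the flask from the start; the feed brings no volume worth counting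

- the flask with the highest amount of target, in percent of the substrate charged ("all alike" if they lie within 1.5 percentage points) (ochre / violet / green / teal / all alike)
- final target, as a percentage of the substrate charged, in ochre
- final target, as a percentage of the substrate charged, in violet
- final target, as a percentage of the substrate charged, in green
- final target, as a percentage of the substrate charged, in teal

Write a and b for the fractions of the substrate and reagent charges still present, and begin with green, in rates. At the start, reagent is used at 8.80 /min, a time constant of 0.114 min, which is far shorter than the run. The side step then runs 2.20 times as fast as the target step. Two things slow these rates. Falling a slows both steps by the same factor, so it cancels from their ratio. Taking b to 0.5 slows the target step by a factor of 2 but the side step by 4, and this shifts the split towards target. Each side turn also takes two reagent, so the share of reagent reaching target is: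

share = g/(g + b), with g = 0.228, the reagent use of the target step over that of the side step with b at full charge

This share climbs from 18.5% at the start. Its value at the middle of the curve is 31.3%, but its true mean over b is higher, so use the mean:

mean share = g ln(1 + 1/g) = 38.4%

Scale that by the charges to get 34.5%, the drawdown yield: target plus isomer of the product, per substrate charged, once reagent has fallen from full charge to zero. Dosing substrate changes a, which cancels, so ochre and teal share green's figure. Step 3 is slow against the run, so take off its forward loss, exp(−k3 t). That gives green 28.7%, ochre 28.7% and teal 28.7%.

In violet, balance the feed against use with a held at 0.7:

b² + g b = 0.199, so b = 0.347

Burning the fed reagent at that level and then drawing the remainder down gives 42.3%, more than the drawdown yield. After the same drift, violet stands at 35.2%.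

The forecast names violet, with 27.5% for ochre, 37.5% for violet, 28.7% for green and 28.5% for teal, since slow feeding “keeps its level low throughout”. Its violet figure is higher than mine.

The flasks give violet: ochre 27.6%, violet 37.5%, green 28.6%, teal 28.0%, so the forecast holds. Violet is not at rest at 2.5 min, with 6.1% of its reagent and 37% of its substrate left. By 25.0 min, ochre holds target 25.6% and isomer of the product 8.94%, summing to 34.5% against the drawdown yield of 34.5%. Teal reads the same, 25.6% and 8.94%. Left ten times as long, until 25.0 min, violet holds reagent at 0%, isomer of the product at 12.0% and target at 34.3%.

The constants used here are those of an exercise; the result is computed.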